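The data stem from a simulated flask with made-up constants; scatter was added.

Read one constant off these runs first: the working time.

| setting | delta | theta | alpha | zeta |
|---|---|---|---|---|
| starting material | 100 mM | 100 mM | 200 mM | 650 mM |
| free catalyst | 10.0 mM | 15.0 mM | 10.0 mM | 10.0 mM |
| time |  |  |  | 54 min |

| run | time / min | [target] / mM |
|---|---|---|
| delta run | 2.2 | 3.0 |
| delta run | 4.1 | 5.3 |
| delta run | 7.8 | 9.7 |
| delta run | 15 | 14.4 |
| delta run | 28 | 21.1 |
| delta run | 54 | 24.4 |
| theta run | 2.2 | 4.7 |
| theta run | 4.1 | 7.3 |
| theta run | 7.8 | 12.9 |
| theta run | 15 | 21.0 |
| theta run | 28 | 27.1 |
| theta run | 54 | 31.4 |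
| alpha run | 2.2 | 3.7 |
| alpha run | 4.1 | 6.3 |
| alpha run | 7.8 | 11.9 |
| alpha run | 15 | 18.9 |
| alpha run | 28 | 26.8 |
| alpha run | 54 | 31.9 |

(standard deviation of a reading: 0.3 mM)

- Overall: starting material -> target, with free catalyst as catalyst.
- Constant volume, constant temperature.
- Bound and free are read together.
- An order is taken over about fifteen percent of the charge, up and down.

- the exponent of [free catalyst] in the starting rate at the charge of the delta run (at the point where two percent of the starting material have become target)
- the exponent of [starting material] in the starting rate at the charge of the delta run (at the point where two percent of the starting material have become target) (one fixed amount of target, the same in the runs compared)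
- target in the zeta run at 54 min, as a share of the starting material charged

Take the rate r as the first reading of target over its time: 1.36 mM/min in delta, 2.14 mM/min in theta and 1.68 mM/min in alpha. The delta run gives 17.9 min for the working time τ, the target at 54 min divided by r. So τ reads 14.7 min in theta and 19.0 min in alpha. Doubling the starting material shifts it by 6.00%, and a first delta reading scatters by 10.0%, so carry the delta value to the zeta run, which has the catalyst charge of delta.

Read the free catalyst exponent as 1.11. Read the starting material exponent across the doubling as 0.303. The rate grows less than the charge, so this is a chord: put the exponent at the delta charge a little above it.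

Now bracket the zeta run with two extremes. If its rate stays at the alpha value, τ gives 30.1 mM, or 4.63% of the charge. If the chord exponent holds up to the zeta charge, the rate is 2.40 mM/min, which gives 43.0 mM, or 6.61%. The alpha rate reads above the delta rate, yet it rose by less than the charge, so my estimate takes the middle: 5.62%.

The forecast gives 0.85, 0.3 and 5.5%, on the ground that “the catalyst is dying, roughly first order”. Its zeta share lies below mine.

The flask gives 1.0, 0.45 and 6.02%. The forecast is low on both orders  and within tolerance on the zeta run.

    free catalyst + starting material ⇌ catalyst-substrate complex, settled at all times (16.60 /M)
    catalyst-substrate complex ⇌ target + free catalyst (0.2298 /min, 2.016 /M/min)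
    free catalyst → spent catalyst (0.03054 /min)
    2 starting material → homo dimer (0.2862 /M/min)

At the start of the zeta run, the catalyst-substrate complex, the resting state, holds 91.5% of the catalyst, so the starting rate is 2.10 mM/min. The zeta target then gives τ = 18.6 min, against the 17.9 min read from delta. The zeta τ stays this short because starting material goes to homo dimer. Without that path, target in the zeta run reaches 15.3% of the charge, so τ is 47.4 min.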